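**Plan**
- Cuts, in retrosynthetic order: (a) the sp2–sp2 bond between butenolide C4 and the trienyl chain (Suzuki–Miyaura); (b) the chain C10=C11 alkene next to it (boryl olefination of an enal); (c) in the oxolan-2-one ring, O1–C5 and C3–C4 together, by a (3+2) heteroannulation of a 2-bromoalk-2-enoic acid with 4-methylpenta-1,3-diene; (d) the C2=C3 bond of that bromo acid (Horner–Wadsworth–Emmons), back to a trisnor aldehyde cut from (2E,6E)-farnesol.
- Enabling feature: ring O1 sits on C5, an allylic carbon (C5 carries the 2-methylprop-1-enyl group), and ring C3 is an sp2 carbon; O1–C5 is therefore an allylic ester bond, open to carboxylate capture of an allylpalladium that is born when an alkenylpalladium at C3 adds to the diene.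
- Forward order: farnesol → silyl ether → terminal alkene cut to the aldehyde → (E)-2-bromoenoic acid → lactone ring closed (key step) → desilylation and oxidation → dienylboronate → butenolide ring, bought as 4-bromofuran-2(5H)-one, joined last.
- Stereochemistry: C5 (R) from the chiral ligand on palladium during the O1–C5 closure; the 3Z alkylidene from the E-selective bromo-olefination and the stereoretentive annulation; 4E and 8E from farnesol; 10E from the chromium-mediated olefination, kept by the coupling.

Key step: step 9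

Assumption: read from the SMILES, the target is the (3Z,5R) isomer with a 4E,8E,10E chain; the sense of induction of the ligand in step 9 cannot be predicted with certainty, so the ligand enantiomer that delivers 5R is taken to be the one used.

**Step 1**
Reactants: 1 (2E,6E)-farnesol; 2 tert-butyl(chloro)diphenylsilane (TBDPSCl)
Product: 3 tert-butyldiphenyl{[(2E,6E)-3,7,11-trimethyldodeca-2,6,10-trien-1-yl]oxy}silane
Conditions: TBDPSCl, imidazole, CH2Cl2, 0 °C to rt
Reagents that add atoms: TBDPSCl, CC(C)(C)[Si](Cl)(c1ccccc1)c1ccccc1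
Why: Imidazole-promoted silylation of the primary allylic alcohol gives a silyl ether that should survive aqueous acid, carbonate, hydroxide and zerovalent palladium, unlike an allylic acetate.

**Step 2**
Reactants: 3 farnesyl silyl ether; 4 N-bromosuccinimide; 5 water
Product: 6 (6E,10E)-3-bromo-12-[(tert-butyldiphenylsilyl)oxy]-2,6,10-trimethyldodeca-6,10-dien-2-ol (racemic)
Conditions: NBS, THF/H2O, 0 °C
Reagents that add atoms: N-bromosuccinimide, O=C1CCC(=O)N1Br; water, O
Why: Terminal-selective bromohydrin formation of a polyprenyl chain in aqueous THF, where the exposed 10,11-alkene takes up bromonium and water opens it at the tertiary carbon; the new CHBr center is racemic and is cut away in step 4.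

**Step 3**
Reactants: 6 bromohydrin
Product: 7 tert-butyl{[(2E,6E)-9-(3,3-dimethyloxiran-2-yl)-3,7-dimethylnona-2,6-dien-1-yl]oxy}diphenylsilane (racemic)
Conditions: K2CO3, MeOH, rt
Reagents that add atoms: none
Why: Intramolecular Williamson etherification, in which the tertiary alkoxide displaces the neighbouring bromide; the silyl ether is stable to carbonate in methanol.

**Step 4**
Reactants: 7 epoxide; 5 water
Product: 9 (4E,8E)-10-[(tert-butyldiphenylsilyl)oxy]-4,8-dimethyldeca-4,8-dienal, via 2,3-diol 8 (not isolated)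
Conditions: H5IO6, THF/H2O, 0 °C
Reagents that add atoms: none
Why: Periodic acid first hydrolyses the epoxide (water attacks the tertiary carbon, so its oxygen later leaves in acetone) and then cleaves the diol in a Malaprade glycol cleavage to the aldehyde.

**Step 5**
Reactants: 10 methyl 2-[bis(2,2,2-trifluoroethoxy)phosphoryl]acetate (Still–Gennari reagent); 11 bromine
Product: 12 methyl 2,2-dibromo-2-[bis(2,2,2-trifluoroethoxy)phosphoryl]acetate
Conditions: Br2, aq NaOH (NaOBr formed in place), 0 °C
Reagents that add atoms: bromine, BrBr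
Why: Exhaustive hypobromite bromination of the doubly activated methylene (haloform-type α-halogenation), the established entry to α-bromophosphonoacetates.

**Step 6**
Reactants: 12 dibromophosphonate
Product: 13 methyl 2-bromo-2-[bis(2,2,2-trifluoroethoxy)phosphoryl]acetate (racemic)
Conditions: SnCl2·2H2O, EtOH/H2O, 0 °C
Reagents that add atoms: none
Why: Divalent tin reductively removes one of the two positive bromines of the doubly activated gem-dibromide (selective monodebromination) and should stop at the monobromide.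

**Step 7**
Reactants: 9 aldehyde; 13 bromophosphonate
Product: 14 methyl (2E,6E,10E)-2-bromo-12-[(tert-butyldiphenylsilyl)oxy]-6,10-dimethyldodeca-2,6,10-trienoate
Conditions: 13, KOt-Bu, 18-crown-6, THF, −78 °C
Reagents that add atoms: methyl 2-bromo-2-[bis(2,2,2-trifluoroethoxy)phosphoryl]acetate, COC(=O)C(Br)P(=O)(OCC(F)(F)F)OCC(F)(F)F
Why: Horner–Wadsworth–Emmons olefination with the bromo analogue of the Still–Gennari reagent, whose trifluoroethyl phosphonate eliminates under kinetic control so that the chain ends up cis to the ester, which is the (E)-α-bromoacrylate.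

**Step 8**
Reactants: 14 bromo ester; 5 water
Product: 15 (2E,6E,10E)-2-bromo-12-[(tert-butyldiphenylsilyl)oxy]-6,10-dimethyldodeca-2,6,10-trienoic acid
Conditions: LiOH·H2O, THF/MeOH/H2O, 0 °C to rt; then 1 M HCl to pH 3
Reagents that add atoms: water, O
Why: Saponification of the methyl ester at low temperature, where the vinylic bromide, the silyl ether and the alkene geometry should stay untouched.

**Step 9**
Reactants: 15 bromo acid; 16 4-methylpenta-1,3-diene
Product: 17 (3Z,5R)-3-[(4E,8E)-10-[(tert-butyldiphenylsilyl)oxy]-4,8-dimethyldeca-4,8-dien-1-ylidene]-5-(2-methylprop-1-en-1-yl)oxolan-2-one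
Conditions: Pd(OAc)2 (5 mol %), H8-BINOL-derived N,N-bis(1-phenylethyl)phosphoramidite (12 mol %, enantiomer chosen for 5R), K2CO3 (2 equiv), 16 (5 equiv), DMF, 50 °C, sealed vessel
Reagents that add atoms: 4-methylpenta-1,3-diene, CC(C)=CC=C
Why: Proposed new method: zerovalent palladium inserts into the C–Br bond of the carboxylate of 15 with retention, the alkenylpalladium adds to the unsubstituted C1=C2 end of diene 16 (the new C3–C4 bond of the lactone), and the allylpalladium that now spans the former diene carbons C2–C4 is captured at C2 by the tethered carboxylate oxygen, which closes the ring through the O1–C5 bond and frees zerovalent palladium again. The closest known reaction type is the Larock heteroannulation of 1,3-dienes by aryl or alkenyl halides that carry a nucleophile (Heck insertion, then Tsuji–Trost capture), known without asymmetric induction for halides bearing carboxylic acid, hydroxyl or amino groups and in enantioselective form for 2-halophenols and 2-haloanilines, but not enantioselectively for a 2-bromoalk-2-enoic acid. The five-membered ring closes in the 5-exo mode at the allyl terminus next to the new CH2, because attack at the CMe2 terminus would need a seven-membered ring with a ring alkene and a tertiary carbon. The C5 stereocenter is set in this C–O bond formation by the chiral phosphoramidite on palladium; the two diastereomeric allyl complexes can exchange faces through the σ-bonded form at the CMe2 end (two identical methyl groups), so the ligand decides which face of C5 the oxygen reaches. The step needs carbopalladation at the terminal CH2 of 16 (secured by the unsubstituted terminus against the blocked CMe2 end), capture before β-hydride elimination (secured by the intramolecular carboxylate) and retention of alkene geometry, so that the E bromide becomes the 3Z alkylidene with the chain still cis to the carbonyl carbon. The silyl ether and the isolated trisubstituted alkenes, which lie trans to palladium or far from it, should not interfere.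

**Step 10**
Reactants: 17 silyl-protected lactone
Product: 18 (3Z,5R)-3-[(4E,8E)-10-hydroxy-4,8-dimethyldeca-4,8-dien-1-ylidene]-5-(2-methylprop-1-en-1-yl)oxolan-2-one
Conditions: TBAF, AcOH, THF, 0 °C to rt
Reagents that add atoms: none
Why: Fluoride-mediated cleavage of the silyl ether, buffered with acetic acid so that the conjugated lactone and the allylic C5–O bond do not meet basic fluoride.

**Step 11**
Reactants: 18 allylic alcohol
Product: 19 (3Z,5R)-3-[(4E,8E)-4,8-dimethyl-10-oxodeca-4,8-dien-1-ylidene]-5-(2-methylprop-1-en-1-yl)oxolan-2-one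
Conditions: MnO2, CH2Cl2, rt
Reagents that add atoms: none
Why: Chemoselective MnO2 oxidation of the primary allylic alcohol to the enal with retention of the E geometry, there being no other oxidizable hydroxyl group.

**Step 12**
Reactants: 19 enal; 20 2-(dichloromethyl)-4,4,5,5-tetramethyl-1,3,2-dioxaborolane
Product: 21 (3Z,5R)-3-[(4E,8E,10E)-4,8-dimethyl-11-(4,4,5,5-tetramethyl-1,3,2-dioxaborolan-2-yl)undeca-4,8,10-trien-1-ylidene]-5-(2-methylprop-1-en-1-yl)oxolan-2-one
Conditions: Cl2CHBpin, CrCl2, LiI, THF, rt
Reagents that add atoms: 2-(dichloromethyl)-4,4,5,5-tetramethyl-1,3,2-dioxaborolane, ClC(Cl)B1OC(C)(C)C(C)(C)O1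
Why: Takai-type boryl olefination, in which the geminal dichromium species from the dihalomethylboronate adds to the aldehyde and eliminates to the (E)-alkenylboronate, while divalent chromium leaves lactones and isolated alkenes alone.

**Step 13**
Reactants: 21 dienylboronate; 22 4-bromofuran-2(5H)-one
Product: 23 (3Z,5R)-3-[(4E,8E,10E)-4,8-dimethyl-11-(5-oxo-2,5-dihydrofuran-3-yl)undeca-4,8,10-trien-1-ylidene]-5-(2-methylprop-1-en-1-yl)oxolan-2-one
Conditions: PdCl2(dppf) (5 mol %), K3PO4, THF/H2O, rt
Reagents that add atoms: 4-bromofuran-2(5H)-one, BrC1=CC(=O)OC1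
Why: Suzuki–Miyaura coupling with retention at both sp2 carbons, in which oxidative addition of zerovalent palladium into the activated β-bromo enoate at room temperature should be far faster than ionization of the allylic lactone with its trisubstituted alkene.

**Compound list**
1 | (2E,6E)-farnesol | CC(C)=CCC/C(C)=C/CC/C(C)=C/CO | starting material
2 | tert-butyl(chloro)diphenylsilane | CC(C)(C)[Si](Cl)(c1ccccc1)c1ccccc1 | starting material
3 | tert-butyldiphenyl{[(2E,6E)-3,7,11-trimethyldodeca-2,6,10-trien-1-yl]oxy}silane | CC(C)=CCC/C(C)=C/CC/C(C)=C/CO[Si](c1ccccc1)(c1ccccc1)C(C)(C)C | intermediate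
4 | N-bromosuccinimide | O=C1CCC(=O)N1Br | starting material
5 | water | O | starting material
6 | (6E,10E)-3-bromo-12-[(tert-butyldiphenylsilyl)oxy]-2,6,10-trimethyldodeca-6,10-dien-2-ol (racemic) | CC(C)(O)C(Br)CC/C(C)=C/CC/C(C)=C/CO[Si](c1ccccc1)(c1ccccc1)C(C)(C)C | intermediate
7 | tert-butyl{[(2E,6E)-9-(3,3-dimethyloxiran-2-yl)-3,7-dimethylnona-2,6-dien-1-yl]oxy}diphenylsilane (racemic) | CC1(C)OC1CC/C(C)=C/CC/C(C)=C/CO[Si](c1ccccc1)(c1ccccc1)C(C)(C)C | intermediate
8 | (6E,10E)-12-[(tert-butyldiphenylsilyl)oxy]-2,6,10-trimethyldodeca-6,10-diene-2,3-diol (racemic, not isolated) | CC(C)(O)C(O)CC/C(C)=C/CC/C(C)=C/CO[Si](c1ccccc1)(c1ccccc1)C(C)(C)C | intermediate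
9 | (4E,8E)-10-[(tert-butyldiphenylsilyl)oxy]-4,8-dimethyldeca-4,8-dienal | O=CCC/C(C)=C/CC/C(C)=C/CO[Si](c1ccccc1)(c1ccccc1)C(C)(C)C | intermediate
10 | methyl 2-[bis(2,2,2-trifluoroethoxy)phosphoryl]acetate | COC(=O)CP(=O)(OCC(F)(F)F)OCC(F)(F)F | starting material
11 | bromine | BrBr | starting material
12 | methyl 2,2-dibromo-2-[bis(2,2,2-trifluoroethoxy)phosphoryl]acetate | COC(=O)C(Br)(Br)P(=O)(OCC(F)(F)F)OCC(F)(F)F | intermediate
13 | methyl 2-bromo-2-[bis(2,2,2-trifluoroethoxy)phosphoryl]acetate (racemic) | COC(=O)C(Br)P(=O)(OCC(F)(F)F)OCC(F)(F)F | intermediate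
14 | methyl (2E,6E,10E)-2-bromo-12-[(tert-butyldiphenylsilyl)oxy]-6,10-dimethyldodeca-2,6,10-trienoate | COC(=O)/C(Br)=C\CC/C(C)=C/CC/C(C)=C/CO[Si](c1ccccc1)(c1ccccc1)C(C)(C)C | intermediate
15 | (2E,6E,10E)-2-bromo-12-[(tert-butyldiphenylsilyl)oxy]-6,10-dimethyldodeca-2,6,10-trienoic acid | OC(=O)/C(Br)=C\CC/C(C)=C/CC/C(C)=C/CO[Si](c1ccccc1)(c1ccccc1)C(C)(C)C | intermediate
16 | 4-methylpenta-1,3-diene | CC(C)=CC=C | starting material
17 | (3Z,5R)-3-[(4E,8E)-10-[(tert-butyldiphenylsilyl)oxy]-4,8-dimethyldeca-4,8-dien-1-ylidene]-5-(2-methylprop-1-en-1-yl)oxolan-2-one | CC(C)=C[C@H]1C/C(=C/CC/C(C)=C/CC/C(C)=C/CO[Si](c2ccccc2)(c2ccccc2)C(C)(C)C)C(=O)O1 | intermediate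
18 | (3Z,5R)-3-[(4E,8E)-10-hydroxy-4,8-dimethyldeca-4,8-dien-1-ylidene]-5-(2-methylprop-1-en-1-yl)oxolan-2-one | CC(C)=C[C@H]1C/C(=C/CC/C(C)=C/CC/C(C)=C/CO)C(=O)O1 | intermediate
19 | (3Z,5R)-3-[(4E,8E)-4,8-dimethyl-10-oxodeca-4,8-dien-1-ylidene]-5-(2-methylprop-1-en-1-yl)oxolan-2-one | CC(C)=C[C@H]1C/C(=C/CC/C(C)=C/CC/C(C)=C/C=O)C(=O)O1 | intermediate
20 | 2-(dichloromethyl)-4,4,5,5-tetramethyl-1,3,2-dioxaborolane | ClC(Cl)B1OC(C)(C)C(C)(C)O1 | starting material
21 | (3Z,5R)-3-[(4E,8E,10E)-4,8-dimethyl-11-(4,4,5,5-tetramethyl-1,3,2-dioxaborolan-2-yl)undeca-4,8,10-trien-1-ylidene]-5-(2-methylprop-1-en-1-yl)oxolan-2-one | CC(C)=C[C@H]1C/C(=C/CC/C(C)=C/CC/C(C)=C/C=C/B2OC(C)(C)C(C)(C)O2)C(=O)O1 | intermediate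
22 | 4-bromofuran-2(5H)-one | BrC1=CC(=O)OC1 | starting material
23 | (3Z,5R)-3-[(4E,8E,10E)-4,8-dimethyl-11-(5-oxo-2,5-dihydrofuran-3-yl)undeca-4,8,10-trien-1-ylidene]-5-(2-methylprop-1-en-1-yl)oxolan-2-one | CC(C)=C[C@H]1C/C(=C/CC/C(C)=C/CC/C(C)=C/C=C/C2=CC(=O)OC2)C(=O)O1 | target

**Count**
Total steps: 13. Longest linear sequence: 11 steps (steps 1–4 and 7–13, from farnesol); steps 5 and 6 make the olefination reagent and join at step 7.

**Steps most likely to fail**

1. Step 9 (proposed new method). What may go wrong: weak enantioface discrimination when the carboxylate captures the allylpalladium, loss of enantiopurity through reversible ionization of the allylic lactone by zerovalent palladium, or β-hydride elimination of the allylpalladium before capture. Fallback with known chemistry, setting out from 15 and 16: the ring is closed without asymmetric induction under ligand-free Larock heteroannulation conditions (Pd(OAc)2, Na2CO3, n-Bu4NCl, DMF, 80 °C) to give racemic (3Z)-3-[(4E,8E)-10-[(tert-butyldiphenylsilyl)oxy]-4,8-dimethyldeca-4,8-dien-1-ylidene]-5-(2-methylprop-1-en-1-yl)oxolan-2-one F1. The stereocenter is then obtained by resolution instead of catalyst control: preparative HPLC on a cellulose-based chiral stationary phase separates the enantiomers, the (3Z,5S)-3-[(4E,8E)-10-[(tert-butyldiphenylsilyl)oxy]-4,8-dimethyldeca-4,8-dien-1-ylidene]-5-(2-methylprop-1-en-1-yl)oxolan-2-one F2 is set aside, and the route is rejoined at 17.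

2. Step 13. What may go wrong: ionization of the allylic C5–O bond of the lactone by zerovalent palladium (racemization or ring opening), or base-induced degradation of the butenolide during the coupling. Fallback without palladium, setting out from 19: commercial 4-methylfuran-2(5H)-one is brominated (NBS, benzoyl peroxide, PhCF3, reflux; Wohl–Ziegler) to 4-(bromomethyl)furan-2(5H)-one F3, which with PPh3 in toluene gives [(5-oxo-2,5-dihydrofuran-3-yl)methyl]triphenylphosphonium bromide F4. Its stabilized, ester-conjugated ylide (K2CO3, 18-crown-6, CH2Cl2, rt) should undergo an E-selective Wittig reaction with enal 19 and give 23 directly, so steps 12 and 13 are both replaced.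

3. Step 7. What may go wrong: erosion of the kinetic selectivity that places the chain cis to the ester, or isomerization to the more stable bromide isomer during olefination and saponification; the wrong isomer would lead to the 3E lactone. Fallback setting out from 9, with the geometry fixed by a syn addition instead of an olefination: Ohira–Bestmann homologation (dimethyl (1-diazo-2-oxopropyl)phosphonate, K2CO3, MeOH) gives tert-butyl{[(2E,6E)-3,7-dimethylundeca-2,6-dien-10-yn-1-yl]oxy}diphenylsilane F5. Deprotonation and acylation (n-BuLi, then ClCO2Me, THF, −78 °C) give methyl (6E,10E)-12-[(tert-butyldiphenylsilyl)oxy]-6,10-dimethyldodeca-6,10-dien-2-ynoate F6. Hydrostannation with syn addition and tin at the α-carbon (Bu3SnH, Pd(PPh3)4, THF, rt) gives methyl (2E,6E,10E)-12-[(tert-butyldiphenylsilyl)oxy]-6,10-dimethyl-2-(tributylstannyl)dodeca-2,6,10-trienoate F7. Bromodestannylation with retention (NBS, MeCN, 0 °C) then returns the route at 14.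

**Further compounds**
F1 | step 9 | racemic (3Z)-3-[(4E,8E)-10-[(tert-butyldiphenylsilyl)oxy]-4,8-dimethyldeca-4,8-dien-1-ylidene]-5-(2-methylprop-1-en-1-yl)oxolan-2-one | CC(C)=CC1C/C(=C/CC/C(C)=C/CC/C(C)=C/CO[Si](c2ccccc2)(c2ccccc2)C(C)(C)C)C(=O)O1
F2 | step 9 | (3Z,5S)-3-[(4E,8E)-10-[(tert-butyldiphenylsilyl)oxy]-4,8-dimethyldeca-4,8-dien-1-ylidene]-5-(2-methylprop-1-en-1-yl)oxolan-2-one | CC(C)=C[C@@H]1C/C(=C/CC/C(C)=C/CC/C(C)=C/CO[Si](c2ccccc2)(c2ccccc2)C(C)(C)C)C(=O)O1
F3 | step 13 | 4-(bromomethyl)furan-2(5H)-one | BrCC1=CC(=O)OC1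
F4 | step 13 | [(5-oxo-2,5-dihydrofuran-3-yl)methyl]triphenylphosphonium bromide | [Br-].O=C1OCC(C[P+](c2ccccc2)(c2ccccc2)c2ccccc2)=C1
F5 | step 7 | tert-butyl{[(2E,6E)-3,7-dimethylundeca-2,6-dien-10-yn-1-yl]oxy}diphenylsilane | C#CCC/C(C)=C/CC/C(C)=C/CO[Si](c1ccccc1)(c1ccccc1)C(C)(C)C
F6 | step 7 | methyl (6E,10E)-12-[(tert-butyldiphenylsilyl)oxy]-6,10-dimethyldodeca-6,10-dien-2-ynoate | COC(=O)C#CCC/C(C)=C/CC/C(C)=C/CO[Si](c1ccccc1)(c1ccccc1)C(C)(C)C
F7 | step 7 | methyl (2E,6E,10E)-12-[(tert-butyldiphenylsilyl)oxy]-6,10-dimethyl-2-(tributylstannyl)dodeca-2,6,10-trienoate | COC(=O)/C(=C\CC/C(C)=C/CC/C(C)=C/CO[Si](c1ccccc1)(c1ccccc1)C(C)(C)C)[Sn](CCCC)(CCCC)CCCC
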